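Ring A of unit 1 (the chromanone carrying the 4-hydroxyphenyl group) bears O1 on C8a and the acyl carbon C4 on C4a as ortho neighbours, with the C5 oxygen next to C4a: the pattern left when a 3-alkoxybenzyne takes up an oxygen and an acyl group. The route therefore inserts 3,5-bis(benzyloxy)benzyne into the O–C(acyl) bond of an (E)-2,3-diarylacrylic acid, forming C8a–O1 and C4–C4a at once and giving the whole 2'-hydroxy-α-aryl chalcone of unit 1. The acid already holds the hindered C3–C8 bond as its α-aryl bond; its α-aryl ring carries a single MOM ether, on the oxygen that becomes O1 of unit 2, and benzyl ethers elsewhere.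

Key step: step 8

Target configuration as read from the SMILES: unit 1 is 2R,3S (2,3-trans); unit 2 is 2S.

Protecting-group design: only one oxygen of the α-aryl ring is a MOM ether, so acid frees a single phenol and unit 2 is built without a free C7 hydroxyl. The starting aldehyde is protected selectively because its chelated hydroxyl is the one left for MOM.

Assumption: (R)-t-BuPyOX is taken to give the 2S sense at unit 2. This assignment would be checked on a model substrate and, if reversed, the enantiomeric ligand would be used under the same conditions. The thiourea pseudo-enantiomer is chosen to deliver the 2R sense at unit 1, and would also be checked on a model substrate.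

**Route**

Step 1
Reactants: 1 2,4,6-trihydroxybenzaldehyde
Product: 2 2,4-bis(benzyloxy)-6-hydroxybenzaldehyde
Conditions: BnBr (2.1 equiv), K2CO3, DMF, 0 °C → rt
Reagents that add atoms: benzyl bromide, BrCc1ccccc1
Why: Williamson ether synthesis under weak base benzylates the para hydroxyl and one ortho hydroxyl, while the remaining ortho hydroxyl stays hydrogen-bonded to the formyl group and is not alkylated at this stoichiometry.

Step 2
Reactants: 2 2,4-bis(benzyloxy)-6-hydroxybenzaldehyde
Product: 3 2,4-bis(benzyloxy)-6-(methoxymethoxy)benzaldehyde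
Conditions: MOMCl, i-Pr2NEt, CH2Cl2, 0 °C → reflux
Reagents that add atoms: chloromethyl methyl ether, COCCl
Why: Williamson-type alkylation of the chelated phenol with the highly reactive α-chloro ether installs the one acid-labile acetal, which marks the oxygen destined to become O1 of unit 2.

Step 3
Reactants: 3 2,4-bis(benzyloxy)-6-(methoxymethoxy)benzaldehyde
Product: 5 2-[2,4-bis(benzyloxy)-6-(methoxymethoxy)phenyl]acetonitrile, via N-(2-aryl-1-tosylethenyl)formamide 4 (not isolated)
Conditions: TosMIC, t-BuOK, DME, −50 °C; then MeOH, reflux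
Reagents that add atoms: p-toluenesulfonylmethyl isocyanide (TosMIC), Cc1ccc(cc1)S(=O)(=O)C[N+]#[C-]
Why: Van Leusen reductive cyanation, in which the TosMIC anion adds to the aldehyde, the adduct opens to formamide 4, and methanolysis with loss of sulfinate gives the one-carbon-homologated nitrile under purely basic conditions that spare the MOM and benzyl ethers.

Step 4
Reactants: 5 2-[2,4-bis(benzyloxy)-6-(methoxymethoxy)phenyl]acetonitrile
Product: 7 2-[2,4-bis(benzyloxy)-6-(methoxymethoxy)phenyl]acetic acid, via arylacetamide 6 (not isolated)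
Conditions: KOH, EtOH/H2O, reflux; then 1 M HCl to pH 4, 0 °C
Reagents that add atoms: potassium hydroxide, [K+].[OH-]; water, O
Why: Alkaline nitrile hydrolysis proceeds through amide 6 to the carboxylate with all ethers base-stable, and the brief cold acidification to pH 4 is too mild to cleave the MOM acetal.

Step 5
Reactants: 7 2-[2,4-bis(benzyloxy)-6-(methoxymethoxy)phenyl]acetic acid; 8 4-(benzyloxy)benzaldehyde
Product: 10 (E)-2-[2,4-bis(benzyloxy)-6-(methoxymethoxy)phenyl]-3-[4-(benzyloxy)phenyl]acrylic acid, via acetic mixed anhydride 9 (not isolated)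
Conditions: Ac2O, Et3N, 110 °C; then H2O, THF, 60 °C
Reagents that add atoms: none
Why: Perkin condensation, in which the enolate of the mixed anhydride of 7 adds to aldehyde 8 and acetate is eliminated to give the E acid with the two aryl groups cis, the usual outcome for arylacetic acids, in an amine-buffered medium that does not harm the MOM ether.

Step 6
Reactants: 11 3,5-bis(benzyloxy)phenol
Product: 12 2-bromo-3,5-bis(benzyloxy)phenol
Conditions: NBS, i-Pr2NH (10 mol%), CH2Cl2, −78 → 0 °C
Reagents that add atoms: N-bromosuccinimide, BrN1C(=O)CCC1=O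
Why: Electrophilic bromination with the amine-activated N-bromo reagent is delivered ortho to the hydroxyl, a position that is also less hindered than the one between the two benzyloxy groups.

Step 7
Reactants: 12 2-bromo-3,5-bis(benzyloxy)phenol
Product: 15 3,5-bis(benzyloxy)-2-(trimethylsilyl)phenyl trifluoromethanesulfonate, via aryl trimethylsilyl ether 13 (not isolated), via lithium 2-silylphenoxide 14 (not isolated)
Conditions: HN(SiMe3)2, THF, 65 °C; evaporate; n-BuLi, THF, −78 °C; Tf2O, −78 → 0 °C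
Reagents that add atoms: hexamethyldisilazane, C[Si](C)(C)N[Si](C)(C)C; trifluoromethanesulfonic anhydride, FC(F)(F)S(=O)(=O)OS(=O)(=O)C(F)(F)F
Why: O-silylation, bromine–lithium exchange, 1,3-silyl shift from oxygen to carbon (retro-Brook rearrangement) and O-triflation of phenoxide 14 is the standard sequence to ortho-silylaryl triflates, the exchange being much faster than benzylic deprotonation at −78 °C.

Step 8
Reactants: 10 (E)-2-[2,4-bis(benzyloxy)-6-(methoxymethoxy)phenyl]-3-[4-(benzyloxy)phenyl]acrylic acid; 15 3,5-bis(benzyloxy)-2-(trimethylsilyl)phenyl trifluoromethanesulfonate (1.5 equiv)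
Product: 17 (E)-1-[2,4-bis(benzyloxy)-6-hydroxyphenyl]-2-[2,4-bis(benzyloxy)-6-(methoxymethoxy)phenyl]-3-[4-(benzyloxy)phenyl]prop-2-en-1-one, via 3,5-bis(benzyloxy)benzyne 16 (not isolated)
Conditions: CsF (4 equiv), THF, 125 °C, sealed tube
Reagents that add atoms: none
Why: Fluoride attacks silicon and expels triflate to give aryne 16; the caesium carboxylate of 10 adds through oxygen to the aryne carbon remote from the flanking benzyloxy group, and the resulting aryl anion, ortho to the new ester, adds to its own carbonyl to give a four-membered adduct that opens to the ortho-acyl phenoxide, protonated to 17. The closest known reaction type is the insertion of arynes into the O–C(acyl) bond of carboxylic acids to give ortho-hydroxyaryl ketones, a Fries-type acyl shift on an aryne-derived aryl anion. No ring is closed and no stereocentre is formed, and the E alkene of 10 is not touched. The selectivity needed is regiochemical, and it is secured by the inductively withdrawing benzyloxy group next to one aryne carbon, which sends oxygen to the distal carbon (future C8a) and the acyl group to the proximal one (future C4a). Acyl transfer should win over simple protonation to the aryl ester because the medium is aprotic and hot and because 10 has no enolisable α-hydrogen. Premature oxa-Michael closure is expected to be slow because the twisted, trisubstituted enone is a poor acceptor and the bifluoride present returns the phenoxide to its hydrogen-bonded neutral form.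

Step 9
Reactants: 17 (E)-1-[2,4-bis(benzyloxy)-6-hydroxyphenyl]-2-[2,4-bis(benzyloxy)-6-(methoxymethoxy)phenyl]-3-[4-(benzyloxy)phenyl]prop-2-en-1-one
Product: 18 (2R,3S)-5,7-bis(benzyloxy)-3-[2,4-bis(benzyloxy)-6-(methoxymethoxy)phenyl]-2-[4-(benzyloxy)phenyl]chroman-4-one
Conditions: N-[3,5-bis(trifluoromethyl)phenyl]thiourea from 9-amino-9-deoxy-epi-quinidine or 9-amino-9-deoxy-epi-quinine (10 mol%, whichever pseudo-enantiomer delivers 2R), toluene, 25 °C
Reagents that add atoms: none
Why: Bifunctional amine–thiourea catalysis of the intramolecular oxa-Michael addition (6-endo-trig), in which the quinuclidine deprotonates the phenol while the thiourea binds the carbonyl so that the phenoxide reaches one face of C2 under catalyst control (2R), and C3 is protonated under thermodynamic control of the amine to the trans (3S) arrangement with both aryl groups equatorial.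

Step 10
Reactants: 18 (2R,3S)-5,7-bis(benzyloxy)-3-[2,4-bis(benzyloxy)-6-(methoxymethoxy)phenyl]-2-[4-(benzyloxy)phenyl]chroman-4-one
Product: 19 (2R,3S)-5,7-bis(benzyloxy)-3-[2,4-bis(benzyloxy)-6-hydroxyphenyl]-2-[4-(benzyloxy)phenyl]chroman-4-one
Conditions: 3 M HCl (aq.), MeOH/THF, 45 °C
Reagents that add atoms: none
Why: Acid-catalysed acetal hydrolysis removes the MOM group under conditions that leave aryl benzyl ethers untouched and are too mild to open the chromanone or to dehydrate the new phenol onto the C4 ketone.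

Step 11
Reactants: 19 (2R,3S)-5,7-bis(benzyloxy)-3-[2,4-bis(benzyloxy)-6-hydroxyphenyl]-2-[4-(benzyloxy)phenyl]chroman-4-one
Product: 21 (2R,3S)-3-[3-acetyl-4,6-bis(benzyloxy)-2-hydroxyphenyl]-5,7-bis(benzyloxy)-2-[4-(benzyloxy)phenyl]chroman-4-one, via aryl acetate 20 (not isolated)
Conditions: Ac2O (1.5 equiv), BF3·OEt2 (3 equiv), CH2Cl2, 0 °C → rt; aq. NaOAc work-up
Reagents that add atoms: acetic anhydride, CC(=O)OC(C)=O
Why: Friedel–Crafts acylation by way of O-acetylation and a boron-mediated Fries shift, in which boron bridging the phenol oxygen and the acyl group should direct acylation of this phloroglucinol-type ring to the only free ortho position (between the hydroxyl and a benzyloxy group) at a temperature that aryl benzyl ethers tolerate.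

Step 12
Reactants: 21 (2R,3S)-3-[3-acetyl-4,6-bis(benzyloxy)-2-hydroxyphenyl]-5,7-bis(benzyloxy)-2-[4-(benzyloxy)phenyl]chroman-4-one
Product: 23 (2R,3S)-5,7-bis(benzyloxy)-3-[5,7-bis(benzyloxy)-4-oxo-4H-chromen-8-yl]-2-[4-(benzyloxy)phenyl]chroman-4-one, via enaminone 22 (not isolated)
Conditions: Me2NCH(OMe)2, toluene, 80 °C; then conc. HCl, CH2Cl2, 25 °C
Reagents that add atoms: N,N-dimethylformamide dimethyl acetal, COC(OC)N(C)C
Why: Condensation of the methyl ketone with the amide acetal gives enaminone 22 and acid then promotes addition of the ortho hydroxyl with loss of dimethylamine (addition–elimination) to close the chromone, a standard chromone synthesis in which the tertiary C3–H of unit 1 cannot condense.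

Step 13
Reactants: 23 (2R,3S)-5,7-bis(benzyloxy)-3-[5,7-bis(benzyloxy)-4-oxo-4H-chromen-8-yl]-2-[4-(benzyloxy)phenyl]chroman-4-one; 24 4-methoxyphenylboronic acid (2 equiv)
Product: 25 (2R,3S)-5,7-bis(benzyloxy)-3-[(2S)-5,7-bis(benzyloxy)-2-(4-methoxyphenyl)-4-oxochroman-8-yl]-2-[4-(benzyloxy)phenyl]chroman-4-one
Conditions: Pd(OCOCF3)2 (10 mol%), (R)-t-BuPyOX [(R)-4-tert-butyl-2-(pyridin-2-yl)-4,5-dihydrooxazole, 12 mol%], NH4PF6 (30 mol%), H2O (5 equiv), ClCH2CH2Cl, 60 °C
Reagents that add atoms: none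
Why: Asymmetric conjugate addition of an arylboronic acid to a chromone with a cationic divalent palladium pyridine-oxazoline catalyst (Hayashi–Miyaura-type 1,4-addition), in which transmetalation, ligand-controlled carbopalladation of C2=C3 (giving 2S) and protonolysis of the palladium enolate take place in a base-free medium that opens neither chromanone.

Step 14
Reactants: 25 (2R,3S)-5,7-bis(benzyloxy)-3-[(2S)-5,7-bis(benzyloxy)-2-(4-methoxyphenyl)-4-oxochroman-8-yl]-2-[4-(benzyloxy)phenyl]chroman-4-one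
Product: 26 (2R,3S)-5,7-dihydroxy-3-[(2S)-5,7-dihydroxy-2-(4-methoxyphenyl)-4-oxochroman-8-yl]-2-(4-hydroxyphenyl)chroman-4-one (CNP0140544.1)
Conditions: H2 (1 atm), 10% Pd/C, EtOAc/MeOH, 25 °C
Reagents that add atoms: none
Why: Catalytic hydrogenolysis cleaves all five aryl benzyl ethers at atmospheric pressure, conditions under which the aryl ketones, the C2–O bonds and the stereocentres of flavanones are routinely preserved, and the methyl ether is inert.

**Compound list**

1 | 2,4,6-trihydroxybenzaldehyde | O=Cc1c(O)cc(O)cc1O | starting material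
2 | 2,4-bis(benzyloxy)-6-hydroxybenzaldehyde | O=Cc1c(O)cc(OCc2ccccc2)cc1OCc1ccccc1 | intermediate
3 | 2,4-bis(benzyloxy)-6-(methoxymethoxy)benzaldehyde | O=Cc1c(OCOC)cc(OCc2ccccc2)cc1OCc1ccccc1 | intermediate
4 | N-{2-[2,4-bis(benzyloxy)-6-(methoxymethoxy)phenyl]-1-tosylethenyl}formamide (alkene geometry not defined) | O=CNC(=Cc1c(OCOC)cc(OCc2ccccc2)cc1OCc1ccccc1)S(=O)(=O)c1ccc(C)cc1 | intermediate (not isolated)
5 | 2-[2,4-bis(benzyloxy)-6-(methoxymethoxy)phenyl]acetonitrile | N#CCc1c(OCOC)cc(OCc2ccccc2)cc1OCc1ccccc1 | intermediate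
6 | 2-[2,4-bis(benzyloxy)-6-(methoxymethoxy)phenyl]acetamide | NC(=O)Cc1c(OCOC)cc(OCc2ccccc2)cc1OCc1ccccc1 | intermediate (not isolated)
7 | 2-[2,4-bis(benzyloxy)-6-(methoxymethoxy)phenyl]acetic acid | OC(=O)Cc1c(OCOC)cc(OCc2ccccc2)cc1OCc1ccccc1 | intermediate
8 | 4-(benzyloxy)benzaldehyde | O=Cc1ccc(OCc2ccccc2)cc1 | starting material
9 | acetic (E)-2-[2,4-bis(benzyloxy)-6-(methoxymethoxy)phenyl]-3-[4-(benzyloxy)phenyl]acrylic anhydride | CC(=O)OC(=O)/C(=C/c1ccc(OCc2ccccc2)cc1)c1c(OCOC)cc(OCc2ccccc2)cc1OCc1ccccc1 | intermediate (not isolated)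
10 | (E)-2-[2,4-bis(benzyloxy)-6-(methoxymethoxy)phenyl]-3-[4-(benzyloxy)phenyl]acrylic acid | OC(=O)/C(=C/c1ccc(OCc2ccccc2)cc1)c1c(OCOC)cc(OCc2ccccc2)cc1OCc1ccccc1 | intermediate
11 | 3,5-bis(benzyloxy)phenol | Oc1cc(OCc2ccccc2)cc(OCc2ccccc2)c1 | starting material
12 | 2-bromo-3,5-bis(benzyloxy)phenol | Oc1cc(OCc2ccccc2)cc(OCc2ccccc2)c1Br | intermediate
13 | [3,5-bis(benzyloxy)-2-bromophenoxy]trimethylsilane | C[Si](C)(C)Oc1cc(OCc2ccccc2)cc(OCc2ccccc2)c1Br | intermediate (not isolated)
14 | lithium 3,5-bis(benzyloxy)-2-(trimethylsilyl)phenoxide | [Li+].[O-]c1cc(OCc2ccccc2)cc(OCc2ccccc2)c1[Si](C)(C)C | intermediate (not isolated)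
15 | 3,5-bis(benzyloxy)-2-(trimethylsilyl)phenyl trifluoromethanesulfonate | C[Si](C)(C)c1c(OCc2ccccc2)cc(OCc2ccccc2)cc1OS(=O)(=O)C(F)(F)F | intermediate
16 | 3,5-bis(benzyloxy)benzyne (1,2-didehydro-3,5-bis(benzyloxy)benzene) | C1#CC(OCc2ccccc2)=CC(OCc2ccccc2)=C1 | intermediate (not isolated)
17 | (E)-1-[2,4-bis(benzyloxy)-6-hydroxyphenyl]-2-[2,4-bis(benzyloxy)-6-(methoxymethoxy)phenyl]-3-[4-(benzyloxy)phenyl]prop-2-en-1-one | O=C(c1c(O)cc(OCc2ccccc2)cc1OCc1ccccc1)/C(=C/c1ccc(OCc2ccccc2)cc1)c1c(OCOC)cc(OCc2ccccc2)cc1OCc1ccccc1 | intermediate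
18 | (2R,3S)-5,7-bis(benzyloxy)-3-[2,4-bis(benzyloxy)-6-(methoxymethoxy)phenyl]-2-[4-(benzyloxy)phenyl]chroman-4-one | COCOc1cc(OCc2ccccc2)cc(OCc2ccccc2)c1[C@@H]1C(=O)c2c(OCc3ccccc3)cc(OCc3ccccc3)cc2O[C@H]1c1ccc(OCc2ccccc2)cc1 | intermediate
19 | (2R,3S)-5,7-bis(benzyloxy)-3-[2,4-bis(benzyloxy)-6-hydroxyphenyl]-2-[4-(benzyloxy)phenyl]chroman-4-one | Oc1cc(OCc2ccccc2)cc(OCc2ccccc2)c1[C@@H]1C(=O)c2c(OCc3ccccc3)cc(OCc3ccccc3)cc2O[C@H]1c1ccc(OCc2ccccc2)cc1 | intermediate
20 | 3,5-bis(benzyloxy)-2-{(2R,3S)-5,7-bis(benzyloxy)-2-[4-(benzyloxy)phenyl]-4-oxochroman-3-yl}phenyl acetate | CC(=O)Oc1cc(OCc2ccccc2)cc(OCc2ccccc2)c1[C@@H]1C(=O)c2c(OCc3ccccc3)cc(OCc3ccccc3)cc2O[C@H]1c1ccc(OCc2ccccc2)cc1 | intermediate (not isolated)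
21 | (2R,3S)-3-[3-acetyl-4,6-bis(benzyloxy)-2-hydroxyphenyl]-5,7-bis(benzyloxy)-2-[4-(benzyloxy)phenyl]chroman-4-one | CC(=O)c1c(O)c([C@@H]2C(=O)c3c(OCc4ccccc4)cc(OCc4ccccc4)cc3O[C@H]2c2ccc(OCc3ccccc3)cc2)c(OCc2ccccc2)cc1OCc1ccccc1 | intermediate
22 | (2R,3S)-5,7-bis(benzyloxy)-3-{4,6-bis(benzyloxy)-3-[(E)-3-(dimethylamino)acryloyl]-2-hydroxyphenyl}-2-[4-(benzyloxy)phenyl]chroman-4-one | CN(C)/C=C/C(=O)c1c(O)c([C@@H]2C(=O)c3c(OCc4ccccc4)cc(OCc4ccccc4)cc3O[C@H]2c2ccc(OCc3ccccc3)cc2)c(OCc2ccccc2)cc1OCc1ccccc1 | intermediate (not isolated)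
23 | (2R,3S)-5,7-bis(benzyloxy)-3-[5,7-bis(benzyloxy)-4-oxo-4H-chromen-8-yl]-2-[4-(benzyloxy)phenyl]chroman-4-one | O=c1ccoc2c([C@@H]3C(=O)c4c(OCc5ccccc5)cc(OCc5ccccc5)cc4O[C@H]3c3ccc(OCc4ccccc4)cc3)c(OCc3ccccc3)cc(OCc3ccccc3)c12 | intermediate
24 | 4-methoxyphenylboronic acid | COc1ccc(B(O)O)cc1 | starting material
25 | (2R,3S)-5,7-bis(benzyloxy)-3-[(2S)-5,7-bis(benzyloxy)-2-(4-methoxyphenyl)-4-oxochroman-8-yl]-2-[4-(benzyloxy)phenyl]chroman-4-one | COc1ccc([C@@H]2CC(=O)c3c(OCc4ccccc4)cc(OCc4ccccc4)c([C@@H]4C(=O)c5c(OCc6ccccc6)cc(OCc6ccccc6)cc5O[C@H]4c4ccc(OCc5ccccc5)cc4)c3O2)cc1 | intermediate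
26 | (2R,3S)-5,7-dihydroxy-3-[(2S)-5,7-dihydroxy-2-(4-methoxyphenyl)-4-oxochroman-8-yl]-2-(4-hydroxyphenyl)chroman-4-one (CNP0140544.1) | COc1ccc([C@@H]2CC(=O)c3c(O)cc(O)c([C@@H]4C(=O)c5c(O)cc(O)cc5O[C@H]4c4ccc(O)cc4)c3O2)cc1 | target

**Step count and risk**

Total step count: 14. Longest linear sequence: 12 steps (steps 1–5, then 8–14); the aryne precursor is a two-step side branch (steps 6–7).

The three steps most likely to fail:

Step 8 (key step). The aryl anion may be protonated before it reaches the hindered carbonyl, so that the aryl ester accumulates, or the product phenoxide may be arylated by further aryne. The fallback avoids the aryne: it sets out from acid 10 (with bromophenol 12) and returns at 17. Acid 10 is esterified with 12 (EDC·HCl, DMAP, CH2Cl2, 25 °C) to give 2-bromo-3,5-bis(benzyloxy)phenyl (E)-2-[2,4-bis(benzyloxy)-6-(methoxymethoxy)phenyl]-3-[4-(benzyloxy)phenyl]acrylate F1. Bromine–lithium exchange (n-BuLi, THF, −100 °C, then warming to −40 °C) generates the same ortho-acyloxy aryl anion with no proton source and no aryne present, and its anionic Fries shift, followed by aqueous NH4Cl, should give chalcone 17.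

Step 9. Facial discrimination at C2 may be insufficient on this hindered, non-activated enone, or enantiopurity may erode through reversible ring opening during the slow closure. The fallback replaces asymmetric catalysis by resolution: it sets out from 17 and returns at 18. Ring closure without stereocontrol (NaOAc, EtOH, 60 °C) should give the racemic trans chromanone, that is 18 together with its mirror image, (2S,3R)-5,7-bis(benzyloxy)-3-[2,4-bis(benzyloxy)-6-(methoxymethoxy)phenyl]-2-[4-(benzyloxy)phenyl]chroman-4-one F2. Preparative chromatography on a chiral stationary phase separates the two. F2 is returned to the racemate with DBU in toluene at 60 °C (ring opening to 17 and re-closure) and resolved again.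

Step 11. Acylation may occur para to the phenol (between the two benzyloxy groups), or the Lewis acid may cause loss or migration of benzyl groups. The fallback builds the acetyl group by cross-coupling: it sets out from 19 and returns at 21. Amine-directed ortho-bromination (NBS, i-Pr2NH cat., CH2Cl2, −78 °C) gives (2R,3S)-5,7-bis(benzyloxy)-3-[4,6-bis(benzyloxy)-3-bromo-2-hydroxyphenyl]-2-[4-(benzyloxy)phenyl]chroman-4-one F3. Stille coupling with tributyl(1-ethoxyvinyl)stannane (Pd(PPh3)4, toluene, 100 °C) gives (2R,3S)-5,7-bis(benzyloxy)-3-[4,6-bis(benzyloxy)-3-(1-ethoxyvinyl)-2-hydroxyphenyl]-2-[4-(benzyloxy)phenyl]chroman-4-one F4. Mild hydrolysis of the enol ether (1 M HCl, THF, 25 °C) then gives acetophenone 21.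

Further compounds
F1 | step 8 | 2-bromo-3,5-bis(benzyloxy)phenyl (E)-2-[2,4-bis(benzyloxy)-6-(methoxymethoxy)phenyl]-3-[4-(benzyloxy)phenyl]acrylate | O=C(Oc1cc(OCc2ccccc2)cc(OCc2ccccc2)c1Br)/C(=C/c1ccc(OCc2ccccc2)cc1)c1c(OCOC)cc(OCc2ccccc2)cc1OCc1ccccc1
F2 | step 9 | (2S,3R)-5,7-bis(benzyloxy)-3-[2,4-bis(benzyloxy)-6-(methoxymethoxy)phenyl]-2-[4-(benzyloxy)phenyl]chroman-4-one | COCOc1cc(OCc2ccccc2)cc(OCc2ccccc2)c1[C@H]1C(=O)c2c(OCc3ccccc3)cc(OCc3ccccc3)cc2O[C@@H]1c1ccc(OCc2ccccc2)cc1
F3 | step 11 | (2R,3S)-5,7-bis(benzyloxy)-3-[4,6-bis(benzyloxy)-3-bromo-2-hydroxyphenyl]-2-[4-(benzyloxy)phenyl]chroman-4-one | Oc1c(Br)c(OCc2ccccc2)cc(OCc2ccccc2)c1[C@@H]1C(=O)c2c(OCc3ccccc3)cc(OCc3ccccc3)cc2O[C@H]1c1ccc(OCc2ccccc2)cc1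
F4 | step 11 | (2R,3S)-5,7-bis(benzyloxy)-3-[4,6-bis(benzyloxy)-3-(1-ethoxyvinyl)-2-hydroxyphenyl]-2-[4-(benzyloxy)phenyl]chroman-4-one | CCOC(=C)c1c(O)c([C@@H]2C(=O)c3c(OCc4ccccc4)cc(OCc4ccccc4)cc3O[C@H]2c2ccc(OCc3ccccc3)cc2)c(OCc2ccccc2)cc1OCc1ccccc1
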